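**Strategy.** The flavone is cut back to a linear aryl pentacarbonyl chain. C2, C3, C4 and the six A-ring carbons C4a–C8a are laid out as a methyl 9-aryl-3,5,7,9-tetraoxononanoate, whose oxygens sit on every second carbon, matching C2–O1, C4=O and the oxygens on C5, C7 and C8a. One base-mediated intramolecular Claisen condensation (chain C6 onto the ester carbon) forms the C4a–C5 bond, closes ring A and aromatises it to a symmetric acylphloroglucinol. Its remaining 1,3-diketone is C4–C3–C2, so dehydration then closes ring C. The B ring enters as a MOM-protected, reverse-prenylated benzoate. The C8 prenyl group is added last by a 5-O-prenyl Claisen–Cope shift.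

Key step: step 8

Remark: the target has no stereocentre, stereogenic axis or configurationally defined double bond; it is achiral, so no step has to control configuration.

**Route**

Step 1
Reactants: 1 methyl 2,4-dihydroxybenzoate; 2 prenyl bromide
Product: 3 methyl 2-hydroxy-4-[(3-methylbut-2-en-1-yl)oxy]benzoate
Conditions: K2CO3, acetone, reflux
Reagents that add atoms: none
Why: Williamson etherification should occur only at the free, more acidic 4-OH, because the 2-OH is held in a hydrogen bond to the ester carbonyl.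

Step 2
Reactants: 3 methyl 2-hydroxy-4-[(3-methylbut-2-en-1-yl)oxy]benzoate
Product: 4 methyl 2-(methoxymethoxy)-4-[(3-methylbut-2-en-1-yl)oxy]benzoate
Conditions: NaH, MOMCl, DMF, 0 °C → rt
Reagents that add atoms: chloromethyl methyl ether (MOMCl), COCCl
Why: Irreversible deprotonation breaks the chelate and the phenoxide is O-alkylated to the MOM acetal, which removes the chelation that would otherwise steer the later [3,3] shift to C3.

Step 3
Reactants: 4 methyl 2-(methoxymethoxy)-4-[(3-methylbut-2-en-1-yl)oxy]benzoate
Product: 5 methyl 4-hydroxy-2-(methoxymethoxy)-5-(2-methylbut-3-en-2-yl)benzoate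
Conditions: PhNEt2, 185 °C, sealed tube, Ar
Reagents that add atoms: none
Why: Aromatic Claisen rearrangement should deliver the allyl-inverted 2-methylbut-3-en-2-yl group to C5 rather than C3, since C3 is flanked by two oxygen substituents and an unchelated meta donor directs away from itself; the basic solvent suppresses acid-induced cyclisation onto the new phenol.

Step 4
Reactants: 5 methyl 4-hydroxy-2-(methoxymethoxy)-5-(2-methylbut-3-en-2-yl)benzoate
Product: 6 methyl 2,4-bis(methoxymethoxy)-5-(2-methylbut-3-en-2-yl)benzoate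
Conditions: MOMCl, i-Pr2NEt, CH2Cl2, 0 °C → reflux
Reagents that add atoms: chloromethyl methyl ether (MOMCl), COCCl
Why: O-alkylation (acetal formation) of the acidic phenol para to the ester gives a benzoate with no acidic hydrogen, fit for polyanion chemistry.

Step 5
Reactants: 7 2,6-dimethyl-4H-pyran-4-one
Product: 8 heptane-2,4,6-trione
Conditions: Ba(OH)2·8H2O, H2O, 70 °C; then cold 2 M HCl, Et2O
Reagents that add atoms: water, O
Why: Hydrolytic ring opening of the 4-pyranone (hydroxide addition at C2, then retro-oxa-Michael opening) gives the triketone as its sparingly soluble barium enolate, which cold acid sets free before it can recyclise.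

Step 6
Reactants: 6 methyl 2,4-bis(methoxymethoxy)-5-(2-methylbut-3-en-2-yl)benzoate; 8 heptane-2,4,6-trione
Product: 9 1-[2,4-bis(methoxymethoxy)-5-(2-methylbut-3-en-2-yl)phenyl]octane-1,3,5,7-tetraone
Conditions: 8 (2 equiv), LDA (commercial solution, 6 equiv), THF, 0 °C; then 6, 0 °C → rt; cold 1 M HCl to pH 4
Reagents that add atoms: none
Why: Claisen-type C-aroylation of a triketone trianion should occur at its terminal, least stabilised carbanion; the ester has no α-hydrogen and the second equivalent of trianion absorbs the more acidic product.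

Step 7
Reactants: 9 1-[2,4-bis(methoxymethoxy)-5-(2-methylbut-3-en-2-yl)phenyl]octane-1,3,5,7-tetraone; 10 dimethyl carbonate
Product: 11 methyl 9-[2,4-bis(methoxymethoxy)-5-(2-methylbut-3-en-2-yl)phenyl]-3,5,7,9-tetraoxononanoate
Conditions: LDA (commercial solution, 5 equiv), THF, −78 → 0 °C; then (MeO)2CO (1.1 equiv), −78 → 0 °C; cold 1 M HCl to pH 4
Reagents that add atoms: none
Why: Terminal C-methoxycarbonylation of a polyketone polyanion with a dialkyl carbonate, as practised on β-diketone dianions, should occur at the methyl carbanion of the tetraanion; the fifth equivalent of base takes up the new acidic C2–H so the product stays fully enolised and does not cyclise in the flask.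

Step 8
Reactants: 11 methyl 9-[2,4-bis(methoxymethoxy)-5-(2-methylbut-3-en-2-yl)phenyl]-3,5,7,9-tetraoxononanoate
Product: 12 1-[2,4-bis(methoxymethoxy)-5-(2-methylbut-3-en-2-yl)phenyl]-3-(2,4,6-trihydroxyphenyl)propane-1,3-dione
Conditions: KOH (excess), MeOH, 0 °C → rt, Ar; then cold 1 M HCl to pH 4–5
Reagents that add atoms: none
Why: Base converts 11 into its polyenolate, the carbanion at chain C6 (between the C5 and C7 carbonyls) adds to the C1 ester carbonyl, methoxide leaves and the 2-acylcyclohexane-1,3,5-trione tautomerises irreversibly to the aromatic triol, i.e. an intramolecular Claisen condensation. The closest known reaction is the alkali-induced Claisen cyclisation of methyl 7-aryl-3,5,7-trioxoheptanoates to 2,4,6-trihydroxybenzophenones, of which this substrate is the next chain homologue. Ring A closes in a 6-(enolendo)-exo-trig mode from chain atoms C1–C6, and the C1–C6 bond (flavone C4a–C5) is the only new skeletal bond. No stereocentre is formed. The step needs C-acylation at the ester in preference to aldol closures onto the C3, C7 or C9 ketones and to O-acylation giving a 4-hydroxy-2-pyranone; in strong base every ketone is a poorly electrophilic enolate, the C9 carbonyl is further deactivated by its ortho and para alkoxy donors, and the acyl terminus is kept as the methyl ester, never the carboxylate, so that it remains the best acceptor. Because the acyl group ends up between two equivalent hydroxyls, the later pyranone closure has no regiochemical choice on ring A.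

Step 9
Reactants: 12 1-[2,4-bis(methoxymethoxy)-5-(2-methylbut-3-en-2-yl)phenyl]-3-(2,4,6-trihydroxyphenyl)propane-1,3-dione
Product: 14 2-[2,4-bis(methoxymethoxy)-5-(2-methylbut-3-en-2-yl)phenyl]-5,7-dihydroxy-4H-chromen-4-one, via 2-hydroxyflavanone hemiketal 13 (not isolated)
Conditions: AcOH, NaOAc, 80 °C
Reagents that add atoms: none
Why: Cyclodehydration of an o-hydroxyaryl 1,3-diketone (the closing stage of a Baker–Venkataraman flavone synthesis) should pass through hemiketal 13 and lose water in buffered acetic acid, which should spare the aryl MOM ethers; the MOM cap on the B-ring ortho oxygen leaves only the A-ring hydroxyls able to close, so a single chromone is expected.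

Step 10
Reactants: 14 2-[2,4-bis(methoxymethoxy)-5-(2-methylbut-3-en-2-yl)phenyl]-5,7-dihydroxy-4H-chromen-4-one
Product: 15 2-[2,4-bis(methoxymethoxy)-5-(2-methylbut-3-en-2-yl)phenyl]-5-hydroxy-7-(methoxymethoxy)-4H-chromen-4-one
Conditions: MOMCl (1.1 equiv), i-Pr2NEt, CH2Cl2, 0 °C → rt
Reagents that add atoms: chloromethyl methyl ether (MOMCl), COCCl
Why: Selective O-alkylation of the acidic, unchelated 7-OH is expected because the 5-OH is tied up in a hydrogen bond to the C4 carbonyl.

Step 11
Reactants: 15 2-[2,4-bis(methoxymethoxy)-5-(2-methylbut-3-en-2-yl)phenyl]-5-hydroxy-7-(methoxymethoxy)-4H-chromen-4-one; 2 prenyl bromide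
Product: 16 2-[2,4-bis(methoxymethoxy)-5-(2-methylbut-3-en-2-yl)phenyl]-7-(methoxymethoxy)-5-[(3-methylbut-2-en-1-yl)oxy]-4H-chromen-4-one
Conditions: prenyl bromide (excess), K2CO3, acetone, reflux
Reagents that add atoms: none
Why: Williamson etherification of the only remaining hydroxyl, the chelated 5-OH, should proceed under forcing conditions as it does for other 5-hydroxyflavones.

Step 12
Reactants: 16 2-[2,4-bis(methoxymethoxy)-5-(2-methylbut-3-en-2-yl)phenyl]-7-(methoxymethoxy)-5-[(3-methylbut-2-en-1-yl)oxy]-4H-chromen-4-one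
Product: 18 2-[2,4-bis(methoxymethoxy)-5-(2-methylbut-3-en-2-yl)phenyl]-5-hydroxy-7-(methoxymethoxy)-8-(3-methylbut-2-en-1-yl)-4H-chromen-4-one, via 6-(1,1-dimethylallyl) ortho-dienone 17 (not isolated)
Conditions: Eu(fod)3 (10 mol %), NaHCO3, PhCl, 85 °C
Reagents that add atoms: none
Why: Europium(III)-catalysed para-Claisen–Cope rearrangement: chelation at O5/C4=O accelerates the [3,3] shift to C6, and a Cope [3,3] shift of dienone 17 followed by enolisation should place an uninverted prenyl group on C8, the position para to O5.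

Step 13
Reactants: 18 2-[2,4-bis(methoxymethoxy)-5-(2-methylbut-3-en-2-yl)phenyl]-5-hydroxy-7-(methoxymethoxy)-8-(3-methylbut-2-en-1-yl)-4H-chromen-4-one
Product: 19 2-[2,4-dihydroxy-5-(2-methylbut-3-en-2-yl)phenyl]-5,7-dihydroxy-8-(3-methylbut-2-en-1-yl)-4H-chromen-4-one (target)
Conditions: 3 M aq. HCl, MeOH, 40 °C
Reagents that add atoms: none
Why: Acid-catalysed acetal methanolysis should remove all three aryl MOM groups at once, under conditions mild enough to avoid addition of the freed phenols to the neighbouring prenyl and 1,1-dimethylallyl double bonds.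

**Compound list**

1 | methyl 2,4-dihydroxybenzoate | COC(=O)c1ccc(O)cc1O | starting material
2 | prenyl bromide (1-bromo-3-methylbut-2-ene) | CC(C)=CCBr | starting material
3 | methyl 2-hydroxy-4-[(3-methylbut-2-en-1-yl)oxy]benzoate | COC(=O)c1ccc(OCC=C(C)C)cc1O | intermediate
4 | methyl 2-(methoxymethoxy)-4-[(3-methylbut-2-en-1-yl)oxy]benzoate | COC(=O)c1ccc(OCC=C(C)C)cc1OCOC | intermediate
5 | methyl 4-hydroxy-2-(methoxymethoxy)-5-(2-methylbut-3-en-2-yl)benzoate | COC(=O)c1cc(C(C)(C)C=C)c(O)cc1OCOC | intermediate
6 | methyl 2,4-bis(methoxymethoxy)-5-(2-methylbut-3-en-2-yl)benzoate | COC(=O)c1cc(C(C)(C)C=C)c(OCOC)cc1OCOC | intermediate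
7 | 2,6-dimethyl-4H-pyran-4-one | Cc1cc(=O)cc(C)o1 | starting material
8 | heptane-2,4,6-trione | CC(=O)CC(=O)CC(=O)C | intermediate
9 | 1-[2,4-bis(methoxymethoxy)-5-(2-methylbut-3-en-2-yl)phenyl]octane-1,3,5,7-tetraone | CC(=O)CC(=O)CC(=O)CC(=O)c1cc(C(C)(C)C=C)c(OCOC)cc1OCOC | intermediate
10 | dimethyl carbonate | COC(=O)OC | starting material
11 | methyl 9-[2,4-bis(methoxymethoxy)-5-(2-methylbut-3-en-2-yl)phenyl]-3,5,7,9-tetraoxononanoate | COC(=O)CC(=O)CC(=O)CC(=O)CC(=O)c1cc(C(C)(C)C=C)c(OCOC)cc1OCOC | intermediate
12 | 1-[2,4-bis(methoxymethoxy)-5-(2-methylbut-3-en-2-yl)phenyl]-3-(2,4,6-trihydroxyphenyl)propane-1,3-dione | O=C(CC(=O)c1c(O)cc(O)cc1O)c1cc(C(C)(C)C=C)c(OCOC)cc1OCOC | intermediate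
13 | 2-[2,4-bis(methoxymethoxy)-5-(2-methylbut-3-en-2-yl)phenyl]-2,5,7-trihydroxy-2,3-dihydro-4H-chromen-4-one (racemic hemiketal, ring tautomer of 12) | O=C1CC(O)(c2cc(C(C)(C)C=C)c(OCOC)cc2OCOC)Oc2cc(O)cc(O)c21 | intermediate (not isolated)
14 | 2-[2,4-bis(methoxymethoxy)-5-(2-methylbut-3-en-2-yl)phenyl]-5,7-dihydroxy-4H-chromen-4-one | C=CC(C)(C)c1cc(-c2cc(=O)c3c(O)cc(O)cc3o2)c(OCOC)cc1OCOC | intermediate
15 | 2-[2,4-bis(methoxymethoxy)-5-(2-methylbut-3-en-2-yl)phenyl]-5-hydroxy-7-(methoxymethoxy)-4H-chromen-4-one | C=CC(C)(C)c1cc(-c2cc(=O)c3c(O)cc(OCOC)cc3o2)c(OCOC)cc1OCOC | intermediate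
16 | 2-[2,4-bis(methoxymethoxy)-5-(2-methylbut-3-en-2-yl)phenyl]-7-(methoxymethoxy)-5-[(3-methylbut-2-en-1-yl)oxy]-4H-chromen-4-one | C=CC(C)(C)c1cc(-c2cc(=O)c3c(OCC=C(C)C)cc(OCOC)cc3o2)c(OCOC)cc1OCOC | intermediate
17 | 2-[2,4-bis(methoxymethoxy)-5-(2-methylbut-3-en-2-yl)phenyl]-7-(methoxymethoxy)-6-(2-methylbut-3-en-2-yl)-6H-chromene-4,5-dione (racemic ortho-dienone) | O=C1C(C(C)(C)C=C)C(OCOC)=CC2=C1C(=O)C=C(c1cc(C(C)(C)C=C)c(OCOC)cc1OCOC)O2 | intermediate (not isolated)
18 | 2-[2,4-bis(methoxymethoxy)-5-(2-methylbut-3-en-2-yl)phenyl]-5-hydroxy-7-(methoxymethoxy)-8-(3-methylbut-2-en-1-yl)-4H-chromen-4-one | C=CC(C)(C)c1cc(-c2cc(=O)c3c(O)cc(OCOC)c(CC=C(C)C)c3o2)c(OCOC)cc1OCOC | intermediate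
19 | 2-[2,4-dihydroxy-5-(2-methylbut-3-en-2-yl)phenyl]-5,7-dihydroxy-8-(3-methylbut-2-en-1-yl)-4H-chromen-4-one (CNP0315714.0, achiral) | C=CC(C)(C)c1cc(-c2cc(=O)c3c(O)cc(O)c(CC=C(C)C)c3o2)c(O)cc1O | target

**Totals**

Total step count: 13.
Longest linear sequence: 12 steps (steps 1–4 and 6–13, from 1); step 5 is a one-step side branch.

**Steps most likely to fail**

Step 8. The polyenolate may close by aldol addition onto one of the ketones or by O-acylation to a pyranone instead of C-acylation at the ester, or the ester may be saponified before it cyclises. The fallback sets out from 6 and comes back to the route at 12; it takes ring A from an aromatic building block instead of cyclising it. Ester 6 is saponified (LiOH, THF–MeOH–H2O, 50 °C) to 2,4-bis(methoxymethoxy)-5-(2-methylbut-3-en-2-yl)benzoic acid F1. F1 is activated with 1,1'-carbonyldiimidazole (THF, rt) as [2,4-bis(methoxymethoxy)-5-(2-methylbut-3-en-2-yl)phenyl](1H-imidazol-1-yl)methanone F2. F2 is added to the lithium polyanion of commercial 2,4,6-trihydroxyacetophenone (LiHMDS, 5 equiv, THF, −78 °C → rt). The ketone enolate should be C-acylated in a Baker–Venkataraman-type Claisen condensation, giving 12 after work-up at pH 4–5.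

Step 7. Proton transfer from the product to unreacted tetraanion, attack of the amide base on the carbonate, or cyclisation of the chain during work-up may erode the methoxycarbonylation. The fallback sets out from 9 and comes back at 11; it separates C–C bond formation from ester formation. The tetraanion of 9 (LDA, THF) is carboxylated with CO2 at −78 °C, and cold acidification gives 9-[2,4-bis(methoxymethoxy)-5-(2-methylbut-3-en-2-yl)phenyl]-3,5,7,9-tetraoxononanoic acid F3. F3 is not stored but esterified at once with trimethylsilyldiazomethane (toluene–MeOH, 0 °C) to 11. The intermediate carboxylate can neither be acylated a second time nor undergo Claisen closure.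

Step 3. The [3,3] shift may go partly to C3, the prenyl ether may fragment with loss of isoprene, or the product may isomerise further (abnormal Claisen) or cyclise onto the phenol at the temperature required. The fallback sets out from 1 and comes back at 6; it makes the aryl–C(quaternary) bond by cross-coupling instead of rearrangement. Ester 1 is brominated para to the 2-OH (NBS, MeCN, 0 °C) to methyl 5-bromo-2,4-dihydroxybenzoate F4. Both phenols are protected (NaH, MOMCl, DMF) to give methyl 5-bromo-2,4-bis(methoxymethoxy)benzoate F5. A ligand-controlled, branch(γ)-selective Suzuki–Miyaura coupling with 3-methylbut-2-en-1-ylboronic acid pinacol ester (Pd precatalyst with a bulky biarylphosphine, K3PO4, THF–H2O, 40–70 °C) should install the 2-methylbut-3-en-2-yl group and give 6 directly, bypassing 3–5.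

**Further compounds**

F1 | step 8 | 2,4-bis(methoxymethoxy)-5-(2-methylbut-3-en-2-yl)benzoic acid | OC(=O)c1cc(C(C)(C)C=C)c(OCOC)cc1OCOC
F2 | step 8 | [2,4-bis(methoxymethoxy)-5-(2-methylbut-3-en-2-yl)phenyl](1H-imidazol-1-yl)methanone | O=C(c1cc(C(C)(C)C=C)c(OCOC)cc1OCOC)n1ccnc1
F3 | step 7 | 9-[2,4-bis(methoxymethoxy)-5-(2-methylbut-3-en-2-yl)phenyl]-3,5,7,9-tetraoxononanoic acid | OC(=O)CC(=O)CC(=O)CC(=O)CC(=O)c1cc(C(C)(C)C=C)c(OCOC)cc1OCOC
F4 | step 3 | methyl 5-bromo-2,4-dihydroxybenzoate | COC(=O)c1cc(Br)c(O)cc1O
F5 | step 3 | methyl 5-bromo-2,4-bis(methoxymethoxy)benzoate | COC(=O)c1cc(Br)c(OCOC)cc1OCOC
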